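The numbers in the tables were computed on assumed constants; the scatter is artificial.

Ask how much starting material is left at the end, not how much is made: the question then becomes a bracket.

| flask | starting material | reagent | remark | time |
|---|---|---|---|---|
| south-east | 10 mM | 4 mM | run made earlier |  |
| south | 10 mM | 9 mM | run made earlier |  |
| north-west | 15 mM | 6 mM | run made earlier |  |
| flask | 10 mM | 6.00 mM |  | 15 min |

| run | time / min | starting material / % | target / % |
|---|---|---|---|
| south-east | 2.00 | 71.4 | 21.8 |
| south-east | 4.00 | 71.1 | 22.8 |
| south-east | 6.00 | 69.0 | 21.4 |
| south-east | 8.00 | 71.9 | 20.3 |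
| south-east | 10.0 | 71.5 | 21.3 |
| south-east | 12.0 | 71.7 | 22.7 |
| south | 1.00 | 49.4 | 39.1 |
| south | 1.50 | 46.0 | 41.5 |
| south | 2.50 | 44.4 | 42.0 |
| south | 4.00 | 45.6 | 42.5 |
| south | 8.00 | 45.1 | 42.9 |
| south | 12.0 | 44.7 | 42.2 |
| north-west | 2.50 | 69.7 | 24.1 |
| north-west | 5.00 | 69.5 | 24.7 |
| north-west | 8.00 | 68.1 | 22.9 |
| north-west | 10.0 | 68.4 | 23.9 |
| north-west | 12.0 | 67.9 | 24.1 |

(standard deviation of a reading: 1 percentage point)

- the numbers in the tables scatter by 1 percentage point (one standard deviation)
- steps under discussion: starting material + reagent <-> target; target <-> isomer of the product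

1. how much of the starting material has reacted by 15 min
2. how much target there is at 15 min, in percent of the starting material charged

Bound it first. One reagent takes one starting material, so 6.00 mM of reagent against 10 mM leaves at least 40.0 % of the starting material: there is less reagent than starting material, so reagent is the limiting reagent. The flask has the same charge of starting material as south-east and more reagent, so take the left-over of that run as the ceiling.

Now tighten. The south-east readings stay flat up to 12.0 min, and 15 min comes later, so treat the flask as standing. Target and isomer of the product both hold reagent, so divide the amount of starting material taken up by the product of the amounts of starting material and reagent left. Averaging flat readings (south from 2.50 min), south-east took 2.89 mM, leaving 71.1 %, south 5.50 mM and north-west 4.69 mM. The quotients are 0.366 mM⁻¹, 0.350 mM⁻¹ and 0.348 mM⁻¹. Keep their mean, the holding number (an apparent equilibrium constant), 0.355 mM⁻¹.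

Solving the flask with the outer quotients leaves 59.0 % to 59.5 %. The holding number leaves 59.3 %. Target was 77.0 % of what reacted in south, so I expect 31.3 % target.

The forecast, holding that “both steps look equilibrated”, says 40.7 % reacted and 31 % target, inside the bracket. The flask gives 40.5 % reacted and 31.4 % target, so 59.5 % left, level with the upper end of the bracket.

    starting material + reagent ⇌ target (K = 270 L mol⁻¹, k = 3.10 L mol⁻¹ s⁻¹)
    target ⇌ isomer of the product (K = 0.290, k = 0.0350 s⁻¹)

The slowest mode of the flask, as it stands at 15.0 min, has a half-life of 0.353 min, far shorter than the 15 min allowed. At 150 min the flask still shows 40.5 % reacted and 31.4 % target. The flask's own holding number is 0.349 mM⁻¹. For the neighbouring flask with 15 mM of reagent, the kept number gives 73.2 % reacted, and that flask stands at 72.9 %.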